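The numbers belong to no real substance.

G 1.5 M; X 0.600 equiv; time 6.0 h

    D ⇌ X.Q, rate k1*(cs1 - [X.Q]) while solid is left; crystals form when [X.Q] > cs1 (cs1 = 0.67 M, k1 = 5.30 × 10⁻⁴ /s)
    X + Q → X.Q (k2 = 0.548 /M/s)
    Q ⇌ E (K3 = 2.6, k3 = 0.260 /s)
    X + E → X.E (k4 = 0.188 /M/s)
    G ⇌ Q (K5 = 0.0396, k5 = 5.85 × 10⁻⁵ /s)

1. X.Q and D together at 6.0 h, in percent of the G charged
2. the change that raises the amount of X.Q and D together at 6.0 h, in percent of the G charged most ("none" if none brings more than 2 percentage points) (noon / dusk / winter / none)
3. amount of X.Q and D together at 6.0 h, in percent of the G charged, after noon

- noon: doubling the amount of X, all else as stated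
- dusk: doubling the solubility in step 1, all else as stated
- winter: doubling the dissolution coefficient of step 1, all else as stated

- what is said of X.Q includes D
- D is a solid; its amount is given per volume of the solution
- run time (flask): 6.0 h

- X.Q is made from X, and X has one other outlet, X.E, so X.Q equals the X used less the X.E made. The reckoning therefore follows one Q molecule and asks for its chances at each fork.

- A first estimate takes the charge of X, 0.900 M: capture of Q then goes at 0.493 /s, faster than passing into E at 0.260 /s, so the first share of X.Q is 65.5 %.
- The objection is that E is not lost: it returns to Q at 0.100 /s, while X captures it at 0.169 /s. Counting every return, the share of X going to X.E at a given X is w/(X + h). Here w is 0.474 M, the ratio of k3 to k2, the loss constant, and h, which adds to it the return rate over k4, is 1.01 M. The selectivity for X.Q at the charge is then 75.1 %.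
- The next objection is that X falls during the run, and towards zero X the share sinks to 52.9 %. Summing the loss over the fall of X gives X.E = w ln[(X at start + h)/(X at end + h)].
- That assumes the charge of X gets used. Reckoned by its forward rate alone, G passes enough to use it by 4.35 h, and the same rate offers 1.08 M of G in the run, so X is the limiting reagent. While X stands near its charge, Q returns to G at 0.00148 /s, which takes hardly any of Q.
- With X reckoned down to zero, X.E is 0.303 M, and X.Q is 39.8 % of the G charged.
- At noon, X starts at 1.80 M, above the G offered, so the X used is the 1.08 M, and the same sum gives 56.4 %, a gain of 17 percentage points. Step 1 moves material between X.Q and D, which are counted together, so dusk and winter are reckoned to bring nothing.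
- The forecast gives 39.8 %, noon as the best change and 56.2 % after it, below this reckoning's noon figure, and says of X that “about two-thirds of it ends up as X.Q”.
- The flask gives 39.8 %, and noon brings 17 points, to 56.4 %. At 6.00 h the flask holds 0 % of its X charge and X.E at 20.2 % of the G charged. The loss constant also reaches a moment inside the run: at 3.00 h, with 22.3 % of the X charge left, it reckons X.E at 14.5 %, and the flask reads 14.5 %.
- For the flask with 1.00 equiv of X, the charge is 1.50 M, above the 1.08 M of G offered, and the loss constant gives 54.0 %. The simulation of that flask gives 53.9 %.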